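At early times the green run gains L at a rate of 0.130 min⁻¹ as a share of the charge, counted from the start to its first reading, but between its last two readings at only 0.0390 min⁻¹. You asked for a quick number, and that drop is where it starts.

- green: G 20 mM; X 1.5 equiv; Q 0.80 mM; run made earlier
- flask: G 20 mM; X 1.50 equiv; Q 0.400 mM; time 40 min; volume of the second phase over the first 1.0

- green (time / min: L / %): 0.833: 10.8; 1.50: 17.8; 2.50: 25.1; 3.00: 27.9; 4.00: 31.8

(standard deviation of a reading: 0.5 percentage points)

1. amount of L at 40 min, in percent of the G charged
2. the change that raises the amount of L at 40 min, in percent of the G charged most ("none" if none brings more than 2 percentage points) (eta / alpha / none)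
3. amount of L at 40 min, in percent of the G charged, after alpha

- eta: doubling the transfer coefficient of X, all else as stated
- alpha: doubling the amount of X, all else as stated

- in the second phase: X; everything else is in the first
- charges count per volume of the first phase; a concentration in a rate is the amount of a species over the volume of its own phase; every rate counts per litre of the first phase
- the earlier runs hold the two phases in the same ratio of volumes as the flask asked about
- no earlier run changes the charge of Q; that part of a forecast is a guess

Time drops out when rate is set against height. The two rates belong to L at the middle of their intervals, 5.40% and 29.8%, so:

fall = (early rate − late rate) / (late height − early height) = 0.371 min⁻¹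

height at zero rate = late height + late rate / fall = 40.4%

This stall height, the amount of L at which the straight line of rate against L reaches zero, is extrapolated from differences of readings that each carry a scatter of 0.5 percentage points, so it stands as an estimate. On that line the gap below it shrinks as exp(−fall × time), and 1/fall, 2.70 min, is far shorter than the 40 min asked. This reckoning therefore puts L at 40.4%.

Q is half its green charge, yet tiny beside X, so the height is carried over unchanged, as a guess. A faster transfer should alter the pace of a curve already flat. That favours alpha, whose size one run cannot show.

The forecast differs, with 22%, alpha as best and 37% after it, reading “Q acting as a catalyst that dies”.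

The flask gives 42.2%; alpha is best, adding 21 points to reach 63.4%, while eta adds 0.14 points.

    G + L → J (k = 0.160 M⁻¹ s⁻¹)
    E ⇌ X, rate k2*([E] - [X]/K2) per volume of the first phase (partition coefficient = 1.60, kL = 0.0610 s⁻¹)
    G + E → L (k = 0.270 M⁻¹ s⁻¹)
    E + Q → Z (k = 6.80 M⁻¹ s⁻¹)

G is the limiting reagent of the flask: 0.075% of it remains at 40.0 min, with X at 31.6% of its charge, and L stands at 42.2% against the stall height of 40.4%. The step from E and Q to Z makes no difference to that L. The neighbour is the same flask read at 10 min, where the shrinking gap leaves 39.4% of L by the same reckoning. That neighbour holds 40.3% of L, 44.0% as J, and 16% of G still there.

The data stem from a simulated flask for substances that don't exist.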